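**Assumption:** the target has no stereocentre. Its only stereochemical element is the E-trisubstituted alkene, with the ring-CH2 and the (CH2)9 chain trans.

## Retrosynthetic overview
- The thioacetate comes from the primary alcohol (Mitsunobu), and the alcohol from its TBS ether.
- The C(sp3)–C(sp2) bond between the pyranone-CH2 and the alkene CH is formed last. It is a Negishi coupling of the 6-CH2-zinc species of 2,3-dimethoxy-5,6-dimethylpyranone with an (E)-vinyl iodide.
- The vinyl iodide comes from Negishi carboalumination/iodination of a terminal alkyne. That alkyne is assembled by a Cu-catalysed Kumada coupling of a C6 Grignard with a C5 alkynyl bromide.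
- The only ring is the γ-pyranone. It is formed by lactonisation of a 3,5-dioxo ester made from methyl methoxyacetate, and the resulting 4-hydroxy-2-pyranone is converted to the 2-methoxy-4-pyranone by O-methylation.

## Route

**Step 1**
Reactants: 1 methyl methoxyacetate; 2 N-methoxy-N-methylpropanamide
Product: 3 methyl 2-methoxy-3-oxopentanoate
Conditions: LDA (1.1 equiv), THF, −78 °C; then 2, −78 → 0 °C; aq NH4Cl
Reagents that add atoms: none
Why: Crossed Claisen acylation of the lithium ester enolate with a Weinreb amide. The chelated tetrahedral intermediate survives until quench, so the reaction stops at the β-keto ester. No stereocentre is kept.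

**Step 2**
Reactants: 3 methyl 2-methoxy-3-oxopentanoate; 4 N-methoxy-N-methylacetamide
Product: 5 methyl 2-methoxy-4-methyl-3,5-dioxohexanoate
Conditions: NaH (1.0 equiv), THF, 0 °C; n-BuLi (1.0 equiv), −78 °C; then 4, −78 → 0 °C; aq NH4Cl
Reagents that add atoms: none
Why: Weiler dianion acylation. The γ-carbanion (C5) is the more basic terminus and is acylated selectively, placing the C5-methyl and the C6 carbonyl in one operation. The C4 epimeric centre is lost on ring formation.

**Step 3**
Reactants: 5 methyl 2-methoxy-4-methyl-3,5-dioxohexanoate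
Product: 6 4-hydroxy-3-methoxy-5,6-dimethyl-2H-pyran-2-one
Conditions: t-BuOK (1.1 equiv), THF, 0 → 25 °C; then 1 M HCl
Reagents that add atoms: none
Why: Base-mediated intramolecular lactonisation. The enolate oxygen of the C6 ketone attacks the methyl ester and MeOH is lost. The acidic 4-hydroxy-pyranone that forms drives the reaction, and this step forms the ring.

**Step 4**
Reactants: 6 4-hydroxy-3-methoxy-5,6-dimethyl-2H-pyran-2-one
Product: 7 2,3-dimethoxy-5,6-dimethyl-4H-pyran-4-one
Conditions: Me3O+BF4− (1.3 equiv), CH2Cl2, 25 °C, 16 h; then sat. aq NaHCO3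
Reagents that add atoms: trimethyloxonium tetrafluoroborate, C[O+](C)C.F[B-](F)(F)F
Why: Meerwein O-methylation under non-basic conditions occurs at the lactone carbonyl oxygen, the most basic site, giving an aromatic 2-methoxy-4-hydroxypyrylium. Loss of the 4-OH proton then gives the 2-methoxy-4-pyranone.

**Step 5**
Reactants: 8 6-bromohexan-1-ol
Product: 9 (6-bromohexyloxy)(tert-butyl)dimethylsilane
Conditions: TBSCl (1.1 equiv), imidazole (2 equiv), DMF, 0 → 25 °C
Reagents that add atoms: TBSCl, CC(C)(C)[Si](C)(C)Cl
Why: Silylation of the primary alcohol. The alkyl bromide is untouched and the TBS group survives the later Grignard, carboalumination and K2CO3 steps.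

**Step 6**
Reactants: 10 trimethylsilylacetylene; 11 1,3-dibromopropane
Product: 12 (5-bromopent-1-yn-1-yl)trimethylsilane
Conditions: n-BuLi (1.0 equiv), THF, −78 → 0 °C; then 11 (4 equiv), DMPU, −78 → 25 °C
Reagents that add atoms: none
Why: SN2 alkylation of a lithium acetylide. Excess dibromide suppresses double alkylation and the TMS group blocks the second acetylenic C–H.

**Step 7**
Reactants: 9 (6-bromohexyloxy)TBS; 12 (5-bromopent-1-yn-1-yl)TMS
Product: 13 trimethyl[11-(TBS-oxy)undec-1-yn-1-yl]silane
Conditions: Mg, THF, reflux (Grignard from 9); then 12, Li2CuCl4 (3 mol %), THF, −10 → 25 °C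
Reagents that add atoms: none
Why: Kumada-type Cu-catalysed alkyl–alkyl coupling of the primary Grignard with the primary bromide. The silyl alkyne and silyl ether are inert. This builds the (CH2)9 chain.

**Step 8**
Reactants: 13
Product: 14 11-(TBS-oxy)undec-1-yne
Conditions: K2CO3 (2 equiv), MeOH, 25 °C, 3 h
Reagents that add atoms: none
Why: Methanolysis of the C(sp)–Si bond. Primary TBS ethers are stable to K2CO3/MeOH.

**Step 9**
Reactants: 14
Product: 15 (E)-tert-butyl[(11-iodo-10-methylundec-10-en-1-yl)oxy]dimethylsilane
Conditions: Me3Al (3 equiv), Cp2ZrCl2 (0.3 equiv), ClCH2CH2Cl, 0 → 25 °C, 12 h; then I2 (1.5 equiv), THF, −30 → 0 °C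
Reagents that add atoms: trimethylaluminium, C[Al](C)C; iodine, II
Why: Negishi Zr-catalysed carboalumination. Syn addition puts Me on the internal carbon and Al on the terminal carbon, trans to the chain. Iodinolysis with retention fixes the E-geometry (I trans to the chain).

**Step 10**
Reactants: 7 2,3-dimethoxy-5,6-dimethylpyranone; 15 vinyl iodide
Product: 16 6-[(2E)-12-(TBS-oxy)-3-methyldodec-2-en-1-yl]-2,3-dimethoxy-5-methyl-4H-pyran-4-one
Conditions: LDA (1.2 equiv), THF, −78 °C, 45 min; ZnCl2 (1.3 equiv), −78 → 0 °C; then 15 (0.8 equiv), Pd(PPh3)4 (5 mol %), 50 °C, 12 h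
Reagents that add atoms: none
Why: The 6-methyl group is vinylogous to the C4 carbonyl, so it alone is acidic. The 5-methyl is not conjugated, and C2/C3 carry OMe. The resulting zinc species undergoes Negishi coupling with the vinyl iodide, with retention of alkene geometry, to give the E-alkene. This is the late fragment coupling.

**Step 11**
Reactants: 16
Product: 17 6-[(2E)-12-hydroxy-3-methyldodec-2-en-1-yl]-2,3-dimethoxy-5-methyl-4H-pyran-4-one
Conditions: CSA (0.2 equiv), MeOH/CH2Cl2 1:1, 0 → 25 °C, 4 h
Reagents that add atoms: none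
Why: Acid-catalysed methanolysis of a primary TBS ether. The pyranone OMe groups are only exchanged with MeOH, which is degenerate, and the trisubstituted alkene is unaffected.

**Step 12**
Reactants: 17
Product: 18 lehualide C
Conditions: PPh3 (1.5 equiv), DIAD (1.5 equiv), AcSH (1.6 equiv), THF, 0 → 25 °C
Reagents that add atoms: thioacetic acid, CC(=O)S
Why: Mitsunobu SN2 displacement of the primary alkoxyphosphonium by thioacetate. There is no stereocentre, and the alkene and pyranone survive.

## Compound list
1 | methyl methoxyacetate | COCC(=O)OC | starting material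
2 | N-methoxy-N-methylpropanamide | CCC(=O)N(C)OC | starting material
3 | methyl 2-methoxy-3-oxopentanoate | CCC(=O)C(OC)C(=O)OC | intermediate
4 | N-methoxy-N-methylacetamide | CC(=O)N(C)OC | starting material
5 | methyl 2-methoxy-4-methyl-3,5-dioxohexanoate | CC(=O)C(C)C(=O)C(OC)C(=O)OC | intermediate
6 | 4-hydroxy-3-methoxy-5,6-dimethyl-2H-pyran-2-one | COC1=C(O)C(C)=C(C)OC1=O | intermediate
7 | 2,3-dimethoxy-5,6-dimethyl-4H-pyran-4-one | COc1oc(C)c(C)c(=O)c1OC | intermediate
8 | 6-bromohexan-1-ol | OCCCCCCBr | starting material
9 | (6-bromohexyloxy)(tert-butyl)dimethylsilane | CC(C)(C)[Si](C)(C)OCCCCCCBr | intermediate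
10 | trimethylsilylacetylene | C[Si](C)(C)C#C | starting material
11 | 1,3-dibromopropane | BrCCCBr | starting material
12 | (5-bromopent-1-yn-1-yl)trimethylsilane | C[Si](C)(C)C#CCCCBr | intermediate
13 | trimethyl[11-(TBS-oxy)undec-1-yn-1-yl]silane | C[Si](C)(C)C#CCCCCCCCCCO[Si](C)(C)C(C)(C)C | intermediate
14 | 11-(TBS-oxy)undec-1-yne | C#CCCCCCCCCCO[Si](C)(C)C(C)(C)C | intermediate
15 | (E)-TBS ether of 11-iodo-10-methylundec-10-en-1-ol | I/C=C(\C)CCCCCCCCCO[Si](C)(C)C(C)(C)C | intermediate
16 | TBS ether of 17 | COc1oc(C/C=C(\C)CCCCCCCCCO[Si](C)(C)C(C)(C)C)c(C)c(=O)c1OC | intermediate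
17 | 6-[(2E)-12-hydroxy-3-methyldodec-2-en-1-yl]-2,3-dimethoxy-5-methylpyran-4-one | COc1oc(C/C=C(\C)CCCCCCCCCO)c(C)c(=O)c1OC | intermediate
18 | lehualide C, S-[(10E)-12-(5,6-dimethoxy-3-methyl-4-oxo-4H-pyran-2-yl)-10-methyldodec-10-en-1-yl] ethanethioate | COc1oc(C/C=C(\C)CCCCCCCCCSC(C)=O)c(C)c(=O)c1OC | target

**Total step count:** 12
**Longest linear sequence:** 7 steps (for example 8 → 9 → 13 → 14 → 15 → 16 → 17 → 18 via Steps 5, 7, 8, 9, 10, 11, 12, or via the pyranone arm Steps 1–4, 10, 11, 12).

## Three steps most likely to fail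
1. **Step 4 (regioselective O2-methylation).** Methylation at O4 would give the isomeric 3,4-dimethoxy-2-pyranone. Fallback: block O4 as the benzyl ether (BnBr, K2CO3). Then alkylate the lactone carbonyl with Me3O+BF4− to the 2-methoxy-4-benzyloxypyrylium salt, and remove the benzyl group by nucleophilic dealkylation (NaI, MeCN).
2. **Step 10 (Pd-catalysed coupling of the lateral zinc species).** Zinc dienolate reactivity, dimerisation or C5 attack could lower the yield. Fallback: lateral lithiation of 7 and a halogen quench (BrCF2CF2Br) to give the 6-(bromomethyl)pyranone. Then insert Zn/LiCl to make the benzylic-type zinc reagent and run the Negishi coupling with 15.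
3. **Step 2 (γ-acylation of the methoxy β-keto ester dianion).** Dianion formation or regioselectivity could be poor. Fallback: use 3-methylpentane-2,4-dione, form its dianion, and acylate it with dimethyl carbonate to give 4-hydroxy-5,6-dimethyl-2-pyranone. Then install 3-OMe by C3 bromination (NBS) and Cu-catalysed methoxylation (CuI, NaOMe) to reach 6.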